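**Retrosynthetic overview**
1. Corymbosin ⇒ 5,7-dihydroxy-3',4',5'-trimethoxyflavone by selective 7-O-methylation as the last step (the chelated 5-OH needs no protection) ⇒ its 5,7-di-O-benzyl ether by hydrogenolysis.
2. Ring C (O1–C2 bond and C2=C3) ⇒ oxidative cyclisation of a 2'-hydroxychalcone.
3. Key C–C bond (chalcone Cα–Cβ, which becomes C3–C2 of the flavone) ⇒ intermolecular Claisen–Schmidt aldol condensation of 2-hydroxy-4,6-bis(benzyloxy)acetophenone with 3,4,5-trimethoxybenzaldehyde.
4. The acetophenone ⇒ phloroacetophenone by chelation-limited double O-benzylation.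
5. Ring order: rings A and B are bought as intact arenes, and the pyranone ring C is the only ring formed (step 3). The main route never exposes the 3,4,5-trimethoxyphenyl ring to a Lewis-acid demethylation.

Assumption: corymbosin has no stereocentre and no stereogenic axis, so it is achiral and there is no enantiomer to select. The only stereochemical elements in the route are transient: the E-alkene of 5 and the racemic centres of 4 and 6.

**Step 1**
Reactants: 1 2,4,6-trihydroxyacetophenone (phloroacetophenone, dried monohydrate)
Product: 2 2-hydroxy-4,6-bis(benzyloxy)acetophenone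
Conditions: BnBr (2.1 equiv), K2CO3 (2.2 equiv), DMF, rt → 60 °C, 6 h
Reagents that add atoms: benzyl bromide, BrCc1ccccc1
Why: In this Williamson ether synthesis the 4-OH and one of the two equivalent ortho-OH groups are alkylated, while the last ortho-OH is locked in a strong hydrogen bond to the ketone and is too poorly nucleophilic to react with about 2 equiv of BnBr; no stereocentre is formed.

**Step 2**
Reactants: 2 2-hydroxy-4,6-bis(benzyloxy)acetophenone; 3 3,4,5-trimethoxybenzaldehyde (1.1 equiv)
Product: 5 (E)-2'-hydroxy-4',6'-bis(benzyloxy)-3,4,5-trimethoxychalcone, via aldol adduct 4 (not isolated)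
Conditions: KOH (50% aq, 10 equiv), EtOH/THF, rt, 36 h; then 1 M HCl to pH 4
Reagents that add atoms: none
Why: In this Claisen–Schmidt (crossed aldol) condensation only the methyl ketone can enolise and only the aldehyde is a good acceptor, so a single intermolecular C–C bond forms, and E1cB loss of water from racemic 4 gives the conjugated E-chalcone under thermodynamic control with the benzyl and methyl ethers inert to base.

**Step 3**
Reactants: 5 (E)-2'-hydroxy-4',6'-bis(benzyloxy)-3,4,5-trimethoxychalcone
Product: 7 5,7-bis(benzyloxy)-3',4',5'-trimethoxyflavone, via flavanone 6 (not isolated)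
Conditions: I2 (10 mol %), DMSO, 120 °C, 3 h
Reagents that add atoms: none
Why: In this I2/DMSO oxidative cyclisation of a 2'-hydroxychalcone, intramolecular oxa-Michael addition gives flavanone 6, whose racemic C2 centre is erased by iodine-catalysed dehydrogenation with DMSO as terminal oxidant, and aryl benzyl and methyl ethers survive.

**Step 4**
Reactants: 7 5,7-bis(benzyloxy)-3',4',5'-trimethoxyflavone
Product: 8 5,7-dihydroxy-3',4',5'-trimethoxyflavone
Conditions: H2 (1 atm), 10% Pd/C, THF/MeOH 1:1, rt, 6 h
Reagents that add atoms: none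
Why: Catalytic hydrogenolysis of the two benzylic C–O bonds is much faster at 1 atm and rt than reduction of the flavone C2=C3 bond (a doubly aryl-conjugated vinylogous ester), and aryl methyl ethers are untouched.

**Step 5**
Reactants: 8 5,7-dihydroxy-3',4',5'-trimethoxyflavone
Product: 9 corymbosin (5-hydroxy-7-methoxy-2-(3,4,5-trimethoxyphenyl)-4H-chromen-4-one)
Conditions: MeI (1.05 equiv), K2CO3 (1.1 equiv), DMF, rt, 12 h
Reagents that add atoms: iodomethane, CI
Why: In this chemoselective Williamson O-methylation the 7-OH (a vinylogous carboxylic acid, pKa about 7–8) is deprotonated and alkylated, while the 5-OH is chelated to C4=O (pKa above 11) and stays free with one equivalent of MeI; no stereocentre is involved.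

**Compound list**
1 | 2,4,6-trihydroxyacetophenone (phloroacetophenone) | CC(=O)c1c(O)cc(O)cc1O | starting material
2 | 2-hydroxy-4,6-bis(benzyloxy)acetophenone | CC(=O)c1c(O)cc(OCc2ccccc2)cc1OCc1ccccc1 | intermediate
3 | 3,4,5-trimethoxybenzaldehyde | COc1cc(C=O)cc(OC)c1OC | starting material
4 | racemic aldol adduct, not isolated: 3-hydroxy-1-[2-hydroxy-4,6-bis(benzyloxy)phenyl]-3-(3,4,5-trimethoxyphenyl)propan-1-one | O=C(CC(O)c1cc(OC)c(OC)c(OC)c1)c1c(O)cc(OCc2ccccc2)cc1OCc1ccccc1 | intermediate
5 | (E)-2'-hydroxy-4',6'-bis(benzyloxy)-3,4,5-trimethoxychalcone | O=C(/C=C/c1cc(OC)c(OC)c(OC)c1)c1c(O)cc(OCc2ccccc2)cc1OCc1ccccc1 | intermediate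
6 | racemic flavanone, not isolated: 5,7-bis(benzyloxy)-2-(3,4,5-trimethoxyphenyl)chroman-4-one | O=C1CC(c2cc(OC)c(OC)c(OC)c2)Oc2cc(OCc3ccccc3)cc(OCc3ccccc3)c21 | intermediate
7 | 5,7-bis(benzyloxy)-3',4',5'-trimethoxyflavone | O=c1cc(-c2cc(OC)c(OC)c(OC)c2)oc2cc(OCc3ccccc3)cc(OCc3ccccc3)c12 | intermediate
8 | 5,7-dihydroxy-3',4',5'-trimethoxyflavone | O=c1cc(-c2cc(OC)c(OC)c(OC)c2)oc2cc(O)cc(O)c12 | intermediate
9 | corymbosin (achiral) | COc1cc(O)c2c(=O)cc(-c3cc(OC)c(OC)c(OC)c3)oc2c1 | target

**Total step count:** 5. **Longest linear sequence:** 5 (1 → 2 → 5 → 7 → 8 → 9).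

**Three steps most likely to fail**

Step 1. The risk is incomplete selectivity: mono- and tri-ethers and some C-benzylated material may contaminate 2. The fallback sets out from 1 and comes back at 2. Instead of stopping at the di-ether, 1 is benzylated exhaustively (BnBr 3.5 equiv, K2CO3, DMF, 80 °C). This gives the single, crystalline 2,4,6-tris(benzyloxy)acetophenone F1. One of its two equivalent ortho benzyl ethers is then removed under chelation control with MgBr2·OEt2 (toluene/Et2O, reflux). Magnesium bound between C=O and the ortho oxygen delivers bromide to that benzyl group only. The magnesium phenolate chelate that results shields the second ortho ether, so the product is 2.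

Step 3. The risks are partial loss of the 5-O-benzyl group, iodination of the electron-rich ring A, or a stall at the flavanone at 120 °C. The fallback sets out from 2 and comes back at 7, and it needs no oxidant. The lithium dianion of 2 (LiHMDS 3.2 equiv, THF, −78 °C) is C-acylated with commercial 3,4,5-trimethoxybenzoyl chloride (COc1cc(C(=O)Cl)cc(OC)c1OC) in an intermolecular Claisen-type condensation. This gives 1-[2-hydroxy-4,6-bis(benzyloxy)phenyl]-3-(3,4,5-trimethoxyphenyl)propane-1,3-dione F2, which already has the flavone oxidation level. Cyclodehydration (cat. p-TsOH, toluene, reflux, Dean–Stark) then gives 7.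

Step 5. The risk is over-methylation at the 5-OH or an incomplete reaction that leaves a mixture hard to separate. The fallback sets out from 8 and comes back at 9. Compound 8, or any mixed fractions, is methylated exhaustively (MeI 3 equiv, K2CO3, DMF, 60 °C) to 5,7,3',4',5'-pentamethoxyflavone F3. The methyl ether peri to the carbonyl is then removed selectively with BCl3 (1.2 equiv, CH2Cl2, −78 → 0 °C). Boron chelated between C4=O and the 5-oxygen directs chloride to that methyl group. The low temperature and near-stoichiometric BCl3 spare the 4'-OMe, and the product is 9.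

**Further compounds**
F1 | step 1 | 2,4,6-tris(benzyloxy)acetophenone | CC(=O)c1c(OCc2ccccc2)cc(OCc2ccccc2)cc1OCc1ccccc1
F2 | step 3 | 1-[2-hydroxy-4,6-bis(benzyloxy)phenyl]-3-(3,4,5-trimethoxyphenyl)propane-1,3-dione | O=C(CC(=O)c1cc(OC)c(OC)c(OC)c1)c1c(O)cc(OCc2ccccc2)cc1OCc1ccccc1
F3 | step 5 | 5,7,3',4',5'-pentamethoxyflavone | COc1cc(OC)c2c(=O)cc(-c3cc(OC)c(OC)c(OC)c3)oc2c1
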